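**Retrosynthetic overview**
1. Ring atoms: C1 = quaternary C(CH3) carrying the long side chain, C2 = CH with the 3-hydroxypropyl chain, C3 = alkylidene carbon, C4 and C5 = CH2, C6 = C(CH3)OH. The enal, the free primary alcohol, the acetate and the C6 methyl group are installed last (allylic oxidation, desilylation, acetylation, methyl addition to a C6 ketone).
2. The side chain is cut at the bond between the carbinol carbon and the disubstituted alkene: catalytic asymmetric addition of an (E)-alkenylzinc, made from (S)-3,7-dimethyloct-6-en-1-yne (from (S)-citronellal), to an (E)-2-methyl enal installed by Wittig reaction.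
3. The only ring is closed at C3–C4 by a nickel-catalysed methylative enone–alkyne cyclisation of an acyclic alkynyl vinyl ketone. The enabling feature: C4 is β to the oxygenated C6 (a masked ketone, so C6(=O)–C5=C4 is a vinyl ketone), and C3 carries the tetrasubstituted exocyclic alkene C3=C(CH3)CHO with CH3 cis to C4, the signature of syn addition of C4 and CH3 across a C3≡C triple bond.
4. The acyclic precursor takes its C1/C2 stereodiad from an Ireland–Claisen rearrangement of the ester of a (2S,3E)-allylic alcohol (from (S)-but-3-yn-2-ol) with 5-silyloxypentanoic acid. The acid becomes the alkyne (Corey–Fuchs, formaldehyde) and the propenyl group becomes the vinyl ketone (ozonolysis, vinyl addition, oxidation).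
5. Ring order: one ring only, the cyclohexane, formed in step 15.

Key step: step 15

Remark (assumption): in step 20 (+)-MIB is assumed to direct the alkenylzinc to the Re face of the enal, by analogy with the Si-face selectivity of (–)-MIB in organozinc additions to aryl and α,β-unsaturated aldehydes. TBS = tert-butyldimethylsilyl, TBDPS = tert-butyldiphenylsilyl; ring atoms are numbered as in the overview.

**Route**

Step 1
Reactants: 1 (S)-but-3-yn-2-ol; 2 tert-butyl(3-iodopropoxy)dimethylsilane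
Product: 4 (2S)-7-(TBS-oxy)hept-3-yn-2-ol, via dilithium alkoxide acetylide 3 (not isolated)
Conditions: n-BuLi (2.1 equiv), THF, –78 → 0 °C; then 2, HMPA, –20 °C → rt
Reagents that add atoms: none
Why: The alkoxide–acetylide dianion is alkylated at carbon by the primary iodide (acetylide SN2 alkylation), and the stereocentre of 1 is not touched.

Step 2
Reactants: 4 (2S)-7-(TBS-oxy)hept-3-yn-2-ol
Product: 6 (2S,3Z)-7-(TBS-oxy)-4-iodohept-3-en-2-ol, via cyclic sodium alkenylaluminate 5 (not isolated)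
Conditions: Red-Al (NaAlH2(OCH2CH2OMe)2), THF, 0 °C → rt; EtOAc; then I2, THF, –78 → 0 °C
Reagents that add atoms: iodine, II
Why: Alkoxide-directed trans-hydroalumination of the propargylic alcohol places aluminium on the distal alkyne carbon in a five-membered chelate, and iodinolysis with retention should give the (Z)-3-iodoallylic alcohol.

Step 3
Reactants: 6 (2S,3Z)-7-(TBS-oxy)-4-iodohept-3-en-2-ol
Product: 7 (2S,3E)-7-(TBS-oxy)-4-methylhept-3-en-2-ol
Conditions: Me2CuLi (from MeLi and CuI, 4 equiv), Et2O, 0 °C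
Reagents that add atoms: lithium dimethylcuprate, [Li+].C[Cu-]C
Why: Gilman cuprate cross-coupling replaces iodine by methyl with retention of alkene geometry, which fixes the (E)-trisubstituted alkene that becomes the quaternary carbon C1.

Step 4
Reactants: 8 δ-valerolactone
Product: 11 5-(TBDPS-oxy)pentanoic acid, via sodium 5-hydroxypentanoate 9 (not isolated), via doubly silylated silyl ester 10 (not isolated)
Conditions: NaOH, MeOH/H2O, rt, concentrate; TBDPSCl, imidazole, DMF, rt; then K2CO3, MeOH/THF/H2O, rt; citric acid to pH 4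
Reagents that add atoms: sodium hydroxide, [Na+].[OH-]; tert-butyl(chloro)diphenylsilane, CC(C)(C)[Si](Cl)(c1ccccc1)c1ccccc1
Why: Saponification opens the lactone, silylation caps both oxygens, and mild base cleaves only the labile silyl ester (standard protection of a hydroxy acid).

Step 5
Reactants: 7 (2S,3E)-7-(TBS-oxy)-4-methylhept-3-en-2-ol; 11 5-(TBDPS-oxy)pentanoic acid
Product: 12 (2S,3E)-7-(TBS-oxy)-4-methylhept-3-en-2-yl 5-(TBDPS-oxy)pentanoate
Conditions: DCC, DMAP (cat.), CH2Cl2, 0 °C → rt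
Reagents that add atoms: none
Why: Steglich esterification acylates the secondary allylic alcohol without touching its stereocentre.

Step 6
Reactants: 12 (2S,3E)-7-(TBS-oxy)-4-methylhept-3-en-2-yl 5-(TBDPS-oxy)pentanoate
Product: 15 (2S,3R,4E)-3-[3-(TBS-oxy)propyl]-2-[3-(TBDPS-oxy)propyl]-3-methylhex-4-enoic acid, via Z-silyl ketene acetal 13 (not isolated), via trimethylsilyl ester 14 (not isolated)
Conditions: LDA, THF/HMPA (4:1), –78 °C; Me3SiCl/Et3N, –78 °C → rt, then 50 °C; aq. citric acid work-up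
Reagents that add atoms: none
Why: Ireland–Claisen rearrangement: enolisation in THF/HMPA should give the (Z)-silyl ketene acetal, and the chair transition state with the carbinol methyl group equatorial transfers the (S)-carbinol configuration to C1 (quaternary) and C2 while forming the (E)-propenyl group.

Step 7
Reactants: 15 the Claisen acid
Product: 16 (2S,3R,4E)-3-[3-(TBS-oxy)propyl]-2-[3-(TBDPS-oxy)propyl]-3-methylhex-4-en-1-ol
Conditions: LiAlH4, THF, 0 °C → rt
Reagents that add atoms: none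
Why: Hydride reduction of the carboxylic acid to the primary alcohol leaves silyl ethers and the alkene untouched.

Step 8
Reactants: 16 the primary alcohol
Product: 17 (2S,3R,4E)-3-[3-(TBS-oxy)propyl]-2-[3-(TBDPS-oxy)propyl]-3-methylhex-4-enal
Conditions: Dess–Martin periodinane, NaHCO3, CH2Cl2, 0 °C → rt
Reagents that add atoms: none
Why: Buffered Dess–Martin oxidation gives the aldehyde without epimerising the adjacent C2 stereocentre.

Step 9
Reactants: 17 the aldehyde
Product: 18 (3R,4R,5E)-1,1-dibromo-4-[3-(TBS-oxy)propyl]-3-[3-(TBDPS-oxy)propyl]-4-methylhepta-1,5-diene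
Conditions: CBr4, PPh3, Et3N, CH2Cl2, 0 °C
Reagents that add atoms: carbon tetrabromide, BrC(Br)(Br)Br
Why: Corey–Fuchs dibromo-olefination (Wittig-type reaction of Ph3P=CBr2) works on α-branched aldehydes under non-epimerising conditions.

Step 10
Reactants: 18 the dibromoalkene
Product: 20 (4S,5R,6E)-5-[3-(TBS-oxy)propyl]-4-[3-(TBDPS-oxy)propyl]-5-methyloct-6-en-2-yn-1-ol, via lithium acetylide 19 (not isolated)
Conditions: n-BuLi (2.2 equiv), THF, –78 → 0 °C; (CH2O)n, –78 °C → rt
Reagents that add atoms: formaldehyde (from paraformaldehyde), C=O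
Why: Second stage of the Corey–Fuchs sequence (bromine–lithium exchange, Fritsch–Buttenberg–Wiechell rearrangement) gives the lithium acetylide, which adds to formaldehyde.

Step 11
Reactants: 20 the propargylic alcohol
Product: 21 TBDPS ether of 20, (4S,5R,6E)-1-(TBDPS-oxy)-5-[3-(TBS-oxy)propyl]-4-[3-(TBDPS-oxy)propyl]-5-methyloct-6-en-2-yne
Conditions: TBDPSCl, imidazole, CH2Cl2, rt
Reagents that add atoms: tert-butyl(chloro)diphenylsilane, CC(C)(C)[Si](Cl)(c1ccccc1)c1ccccc1
Why: Standard silylation of a primary alcohol.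

Step 12
Reactants: 21 the enyne
Product: 23 (2S,3R)-6-(TBDPS-oxy)-2-[3-(TBS-oxy)propyl]-3-[3-(TBDPS-oxy)propyl]-2-methylhex-4-ynal, via ozonide 22 (not isolated)
Conditions: O3, CH2Cl2, –78 °C (Sudan Red end-point); then PPh3, –78 °C → rt
Reagents that add atoms: ozone, [O-][O+]=O
Why: Ozonolysis cleaves the disubstituted alkene far faster than the alkyne, and reductive work-up gives the aldehyde at the future C6.

Step 13
Reactants: 23 the ynal
Product: 24 (4S,5R)-8-(TBDPS-oxy)-4-[3-(TBS-oxy)propyl]-5-[3-(TBDPS-oxy)propyl]-4-methyloct-1-en-6-yn-3-ol (both C3 epimers)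
Conditions: CH2=CHMgBr, THF, –78 °C
Reagents that add atoms: vinylmagnesium bromide, C=C[Mg]Br
Why: Grignard addition to the non-enolisable neopentyl aldehyde; the new carbinol centre forms as a mixture, which is of no consequence because it is oxidised in the next step.

Step 14
Reactants: 24 the allylic alcohol
Product: 25 (4S,5R)-8-(TBDPS-oxy)-4-[3-(TBS-oxy)propyl]-5-[3-(TBDPS-oxy)propyl]-4-methyloct-1-en-6-yn-3-one
Conditions: Dess–Martin periodinane, NaHCO3, CH2Cl2, 0 °C; used at once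
Reagents that add atoms: none
Why: Neutral Dess–Martin oxidation of the allylic alcohol gives the sensitive vinyl ketone without conjugate addition or polymerisation.

Step 15
Reactants: 25 the alkynyl vinyl ketone
Product: 27 (2S,3R,4Z)-4-[1-(TBDPS-oxy)propan-2-ylidene]-2-[3-(TBS-oxy)propyl]-3-[3-(TBDPS-oxy)propyl]-2-methylcyclohexan-1-one, via trimethylsilyl enol ether 26 (not isolated)
Conditions: Ni(cod)2 (10 mol %), Me2Zn (2.5 equiv), Me3SiCl (2 equiv), THF, 0 °C → rt, 25 added over 2 h; then aq. citric acid, THF, 0 °C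
Reagents that add atoms: dimethylzinc, C[Zn]C
Why: Proposed new method: zerovalent nickel and Me3SiCl are expected to convert the vinyl ketone, in its s-trans geometry, into a 1-siloxy-η3-allylnickel chloride whose unsubstituted terminus (C4) adds to the tethered alkyne by syn migratory insertion, and the resulting exocyclic alkenylnickel is methylated by Me2Zn (transmetalation, C–C reductive elimination) to release silyl enol ether 26, hydrolysed to 27 on work-up. The closest known reaction type is the nickel-catalysed alkylative three-component coupling of enones, alkynes and organozincs (intermolecular with Me3SiCl, and intramolecular for alkynes tethered to the enone β-carbon); new here is that the tether runs through the carbonyl carbon, so the enone is engaged in an endo sense. The ring closes 6-exo-dig at the alkyne (6-endo-trig at the enone). No stereocentre is created; the only new stereo-element, the tetrasubstituted C3=C alkene, follows from syn addition of C4 and CH3 across the triple bond, which places CH3 cis to C4 and the silyloxymethyl group cis to C2. The step needs chemoselectivity for alkyne insertion over direct methyl transfer to the allylnickel and 6-exo over 7-endo regioselectivity; the three-atom tether, the quaternary C1 (Thorpe–Ingold compression) and the branch at C2 hold the alkyne next to the enone β-carbon, and slow addition of 25 keeps bimolecular pathways down.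

Step 16
Reactants: 27 the cyclohexanone
Product: 28 (2S,3R,4Z)-2-(3-hydroxypropyl)-4-[1-(TBDPS-oxy)propan-2-ylidene]-3-[3-(TBDPS-oxy)propyl]-2-methylcyclohexan-1-one
Conditions: HF·pyridine, pyridine, THF, 0 °C
Reagents that add atoms: none
Why: Buffered HF·pyridine cleaves the primary TBS ether much faster than primary TBDPS ethers (selective desilylation), and the alcohol-free medium avoids ketal formation at C6.

Step 17
Reactants: 28 the hydroxy ketone
Product: 29 (2S,3R,4Z)-2-(3-oxopropyl)-4-[1-(TBDPS-oxy)propan-2-ylidene]-3-[3-(TBDPS-oxy)propyl]-2-methylcyclohexan-1-one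
Conditions: Dess–Martin periodinane, NaHCO3, CH2Cl2, 0 °C → rt
Reagents that add atoms: none
Why: Dess–Martin oxidation converts the primary alcohol into the aldehyde, while the hindered ketone and its tertiary hemiketal form cannot be oxidised.

Step 18
Reactants: 29 the keto aldehyde
Product: 30 (2S,3R,4Z)-2-[(3E)-4-methyl-5-oxopent-3-en-1-yl]-4-[1-(TBDPS-oxy)propan-2-ylidene]-3-[3-(TBDPS-oxy)propyl]-2-methylcyclohexan-1-one
Conditions: Ph3P=C(CH3)CHO, toluene, 80 °C
Reagents that add atoms: 2-(triphenylphosphoranylidene)propanal, CC(C=O)=P(c1ccccc1)(c1ccccc1)c1ccccc1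
Why: Wittig reaction with the stabilised ylide should give the (E)-2-methyl enal and react only with the aldehyde, not with the hindered α-quaternary ketone.

Step 19
Reactants: 31 (S)-citronellal
Product: 33 (3S)-3,7-dimethyloct-6-en-1-yne, via alkenyl nonaflate 32 (not isolated)
Conditions: C4F9SO2F, phosphazene base P2-Et (2.2 equiv), DMF, –20 °C → rt
Reagents that add atoms: none
Why: The enolisable aldehyde is converted into its alkenyl nonaflate, which eliminates under the phosphazene base to the terminal alkyne (carbonyl-to-alkyne dehydration); the stereocentre is β to the carbonyl and is not involved.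

Step 20
Reactants: 30 the keto enal; 33 (3S)-3,7-dimethyloct-6-en-1-yne
Product: 36 (2S,3R,4Z)-2-[(3E,5R,6E,8S)-5-hydroxy-4,8,12-trimethyltrideca-3,6,11-trien-1-yl]-4-[1-(TBDPS-oxy)propan-2-ylidene]-3-[3-(TBDPS-oxy)propyl]-2-methylcyclohexan-1-one, via alkenyldicyclohexylborane 34 (not isolated), via alkenylmethylzinc 35 (not isolated)
Conditions: 33, Cy2BH, toluene, 0 °C → rt; Me2Zn, –78 °C; (+)-MIB (5 mol %); then 30, –20 → 0 °C
Reagents that add atoms: none
Why: Hydroboration of the terminal alkyne gives the (E)-alkenylborane, and boron-to-zinc exchange followed by amino-alcohol-catalysed 1,2-addition (catalytic asymmetric alkenylzinc addition) should deliver the alkenyl group to the Re face of the enal, setting the (R)-carbinol by catalyst control while the hindered ketone is not attacked.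

Step 21
Reactants: 36 the keto alcohol
Product: 37 (1S,2S,3R,4Z)-2-[(3E,5R,6E,8S)-5-hydroxy-4,8,12-trimethyltrideca-3,6,11-trien-1-yl]-4-[1-(TBDPS-oxy)propan-2-ylidene]-3-[3-(TBDPS-oxy)propyl]-1,2-dimethylcyclohexan-1-ol
Conditions: MeLi, CeCl3, THF, –78 °C
Reagents that add atoms: methyllithium, [Li]C
Why: Organocerium addition avoids enolisation of the hindered ketone, and in the chair that keeps the C2 chain axial (to avoid allylic 1,3-strain with the exocyclic alkene) the face syn to that chain is blocked, so methyl is expected to enter equatorially, trans to the C2 chain, giving the (S)-carbinol at C6.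

Step 22
Reactants: 37 the diol
Product: 38 secondary acetate of 37 (5R-acetoxy; tertiary alcohol free)
Conditions: Ac2O, pyridine, DMAP (cat.), CH2Cl2, 0 °C
Reagents that add atoms: acetic anhydride, CC(=O)OC(C)=O
Why: Acylation of the secondary allylic alcohol is much faster than that of the hindered tertiary alcohol, which stays free.

Step 23
Reactants: 38 the bis-silyl acetate
Product: 39 (5R)-acetate triol with both primary alcohols and the tertiary alcohol free
Conditions: HF·pyridine, pyridine, THF, 0 °C → rt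
Reagents that add atoms: none
Why: Buffered fluoride desilylation removes both primary TBDPS ethers while the allylic acetate survives.

Step 24
Reactants: 39 the triol
Product: 40 CNP0259235.1, (2Z)-2-[(2R,3S,4S)-3-[(3E,5R,6E,8S)-5-acetoxy-4,8,12-trimethyltrideca-3,6,11-trien-1-yl]-4-hydroxy-2-(3-hydroxypropyl)-3,4-dimethylcyclohexylidene]propanal
Conditions: MnO2, CH2Cl2, rt
Reagents that add atoms: none
Why: MnO2 oxidises only the allylic primary alcohol to the enal, leaving the saturated primary alcohol, the tertiary alcohol, the acetate and the alkene geometry unchanged.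

**Compound list**
1 | (S)-but-3-yn-2-ol | C[C@H](O)C#C | starting material
2 | tert-butyl(3-iodopropoxy)dimethylsilane | CC(C)(C)[Si](C)(C)OCCCI | starting material
3 | dilithium alkoxide acetylide of 1 | [Li+].[Li+].C[C@H]([O-])C#[C-] | intermediate
4 | (2S)-7-(TBS-oxy)hept-3-yn-2-ol | C[C@H](O)C#CCCCO[Si](C)(C)C(C)(C)C | intermediate
5 | cyclic sodium alkenylaluminate (Al on C4, chelated by the alkoxide) | C[C@@H]1O[Al-](OCCOC)(OCCOC)C(CCCO[Si](C)(C)C(C)(C)C)=C1.[Na+] | intermediate
6 | (2S,3Z)-7-(TBS-oxy)-4-iodohept-3-en-2-ol | C[C@H](O)/C=C(\I)CCCO[Si](C)(C)C(C)(C)C | intermediate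
7 | (2S,3E)-7-(TBS-oxy)-4-methylhept-3-en-2-ol | C[C@H](O)/C=C(\C)CCCO[Si](C)(C)C(C)(C)C | intermediate
8 | δ-valerolactone | O=C1CCCCO1 | starting material
9 | sodium 5-hydroxypentanoate | [Na+].[O-]C(=O)CCCCO | intermediate
10 | tert-butyldiphenylsilyl 5-(TBDPS-oxy)pentanoate | CC(C)(C)[Si](c1ccccc1)(c1ccccc1)OCCCCC(=O)O[Si](c1ccccc1)(c1ccccc1)C(C)(C)C | intermediate
11 | 5-(TBDPS-oxy)pentanoic acid | OC(=O)CCCCO[Si](c1ccccc1)(c1ccccc1)C(C)(C)C | intermediate
12 | (2S,3E)-7-(TBS-oxy)-4-methylhept-3-en-2-yl 5-(TBDPS-oxy)pentanoate | C[C@H](OC(=O)CCCCO[Si](c1ccccc1)(c1ccccc1)C(C)(C)C)/C=C(\C)CCCO[Si](C)(C)C(C)(C)C | intermediate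
13 | (Z)-trimethylsilyl ketene acetal of 12 (alkyl chain cis to OSiMe3) | C[C@H](O/C(O[Si](C)(C)C)=C/CCCO[Si](c1ccccc1)(c1ccccc1)C(C)(C)C)/C=C(\C)CCCO[Si](C)(C)C(C)(C)C | intermediate
14 | trimethylsilyl ester of 15 | CC(C)(C)[Si](C)(C)OCCC[C@@](/C=C/C)(C)[C@H](CCCO[Si](c1ccccc1)(c1ccccc1)C(C)(C)C)C(=O)O[Si](C)(C)C | intermediate
15 | (2S,3R,4E)-3-[3-(TBS-oxy)propyl]-2-[3-(TBDPS-oxy)propyl]-3-methylhex-4-enoic acid | CC(C)(C)[Si](C)(C)OCCC[C@@](/C=C/C)(C)[C@H](CCCO[Si](c1ccccc1)(c1ccccc1)C(C)(C)C)C(=O)O | intermediate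
16 | (2S,3R,4E)-3-[3-(TBS-oxy)propyl]-2-[3-(TBDPS-oxy)propyl]-3-methylhex-4-en-1-ol | CC(C)(C)[Si](C)(C)OCCC[C@@](/C=C/C)(C)[C@H](CCCO[Si](c1ccccc1)(c1ccccc1)C(C)(C)C)CO | intermediate
17 | (2S,3R,4E)-3-[3-(TBS-oxy)propyl]-2-[3-(TBDPS-oxy)propyl]-3-methylhex-4-enal | CC(C)(C)[Si](C)(C)OCCC[C@@](/C=C/C)(C)[C@H](CCCO[Si](c1ccccc1)(c1ccccc1)C(C)(C)C)C=O | intermediate
18 | (3R,4R,5E)-1,1-dibromo-4-[3-(TBS-oxy)propyl]-3-[3-(TBDPS-oxy)propyl]-4-methylhepta-1,5-diene | CC(C)(C)[Si](C)(C)OCCC[C@@](/C=C/C)(C)[C@H](CCCO[Si](c1ccccc1)(c1ccccc1)C(C)(C)C)C=C(Br)Br | intermediate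
19 | lithium acetylide from 18 | CC(C)(C)[Si](C)(C)OCCC[C@@](/C=C/C)(C)[C@H](CCCO[Si](c1ccccc1)(c1ccccc1)C(C)(C)C)C#C[Li] | intermediate
20 | (4S,5R,6E)-5-[3-(TBS-oxy)propyl]-4-[3-(TBDPS-oxy)propyl]-5-methyloct-6-en-2-yn-1-ol | CC(C)(C)[Si](C)(C)OCCC[C@@](/C=C/C)(C)[C@H](CCCO[Si](c1ccccc1)(c1ccccc1)C(C)(C)C)C#CCO | intermediate
21 | TBDPS ether of 20 | CC(C)(C)[Si](C)(C)OCCC[C@@](/C=C/C)(C)[C@H](CCCO[Si](c1ccccc1)(c1ccccc1)C(C)(C)C)C#CCO[Si](c1ccccc1)(c1ccccc1)C(C)(C)C | intermediate
22 | ozonide (1,2,4-trioxolane) of 21 | CC(C)(C)[Si](C)(C)OCCC[C@@](C1OOC(C)O1)(C)[C@H](CCCO[Si](c1ccccc1)(c1ccccc1)C(C)(C)C)C#CCO[Si](c1ccccc1)(c1ccccc1)C(C)(C)C | intermediate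
23 | (2S,3R)-6-(TBDPS-oxy)-2-[3-(TBS-oxy)propyl]-3-[3-(TBDPS-oxy)propyl]-2-methylhex-4-ynal | CC(C)(C)[Si](C)(C)OCCC[C@@](C=O)(C)[C@H](CCCO[Si](c1ccccc1)(c1ccccc1)C(C)(C)C)C#CCO[Si](c1ccccc1)(c1ccccc1)C(C)(C)C | intermediate
24 | (4S,5R)-8-(TBDPS-oxy)-4-[3-(TBS-oxy)propyl]-5-[3-(TBDPS-oxy)propyl]-4-methyloct-1-en-6-yn-3-ol (C3 epimers) | CC(C)(C)[Si](C)(C)OCCC[C@@](C(O)C=C)(C)[C@H](CCCO[Si](c1ccccc1)(c1ccccc1)C(C)(C)C)C#CCO[Si](c1ccccc1)(c1ccccc1)C(C)(C)C | intermediate
25 | (4S,5R)-8-(TBDPS-oxy)-4-[3-(TBS-oxy)propyl]-5-[3-(TBDPS-oxy)propyl]-4-methyloct-1-en-6-yn-3-one | CC(C)(C)[Si](C)(C)OCCC[C@@](C(=O)C=C)(C)[C@H](CCCO[Si](c1ccccc1)(c1ccccc1)C(C)(C)C)C#CCO[Si](c1ccccc1)(c1ccccc1)C(C)(C)C | intermediate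
26 | trimethylsilyl enol ether of 27 | CC(C)(C)[Si](C)(C)OCCC[C@@]1(C)[C@H](CCCO[Si](c2ccccc2)(c2ccccc2)C(C)(C)C)/C(=C(/C)CO[Si](c2ccccc2)(c2ccccc2)C(C)(C)C)CC=C1O[Si](C)(C)C | intermediate
27 | (2S,3R,4Z)-4-[1-(TBDPS-oxy)propan-2-ylidene]-2-[3-(TBS-oxy)propyl]-3-[3-(TBDPS-oxy)propyl]-2-methylcyclohexan-1-one | CC(C)(C)[Si](C)(C)OCCC[C@@]1(C)[C@H](CCCO[Si](c2ccccc2)(c2ccccc2)C(C)(C)C)/C(=C(/C)CO[Si](c2ccccc2)(c2ccccc2)C(C)(C)C)CCC1=O | intermediate
28 | (2S,3R,4Z)-2-(3-hydroxypropyl) analogue of 27 | OCCC[C@@]1(C)[C@H](CCCO[Si](c2ccccc2)(c2ccccc2)C(C)(C)C)/C(=C(/C)CO[Si](c2ccccc2)(c2ccccc2)C(C)(C)C)CCC1=O | intermediate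
29 | (2S,3R,4Z)-2-(3-oxopropyl) analogue of 27 | O=CCC[C@@]1(C)[C@H](CCCO[Si](c2ccccc2)(c2ccccc2)C(C)(C)C)/C(=C(/C)CO[Si](c2ccccc2)(c2ccccc2)C(C)(C)C)CCC1=O | intermediate
30 | (2S,3R,4Z)-2-[(3E)-4-methyl-5-oxopent-3-en-1-yl] keto enal | O=C/C(C)=C/CC[C@@]1(C)[C@H](CCCO[Si](c2ccccc2)(c2ccccc2)C(C)(C)C)/C(=C(/C)CO[Si](c2ccccc2)(c2ccccc2)C(C)(C)C)CCC1=O | intermediate
31 | (S)-citronellal | O=CC[C@@H](C)CCC=C(C)C | starting material
32 | alkenyl nonaflate of 31 (E/Z mixture) | CC(C)=CCC[C@H](C)C=COS(=O)(=O)C(F)(F)C(F)(F)C(F)(F)C(F)(F)F | intermediate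
33 | (3S)-3,7-dimethyloct-6-en-1-yne | C#C[C@@H](C)CCC=C(C)C | intermediate
34 | dicyclohexyl[(1E,3S)-3,7-dimethylocta-1,6-dien-1-yl]borane | CC(C)=CCC[C@H](C)/C=C/B(C1CCCCC1)C1CCCCC1 | intermediate
35 | [(1E,3S)-3,7-dimethylocta-1,6-dien-1-yl](methyl)zinc | CC(C)=CCC[C@H](C)/C=C/[Zn]C | intermediate
36 | keto bis-allylic alcohol (5R,8S side chain; ring 2S,3R,4Z) | O[C@H](/C=C/[C@@H](C)CCC=C(C)C)/C(C)=C/CC[C@@]1(C)[C@H](CCCO[Si](c2ccccc2)(c2ccccc2)C(C)(C)C)/C(=C(/C)CO[Si](c2ccccc2)(c2ccccc2)C(C)(C)C)CCC1=O | intermediate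
37 | diol (secondary 5R alcohol, tertiary 1S alcohol) | O[C@H](/C=C/[C@@H](C)CCC=C(C)C)/C(C)=C/CC[C@@]1(C)[C@H](CCCO[Si](c2ccccc2)(c2ccccc2)C(C)(C)C)/C(=C(/C)CO[Si](c2ccccc2)(c2ccccc2)C(C)(C)C)CC[C@]1(C)O | intermediate
38 | bis-TBDPS acetate | CC(=O)O[C@H](/C=C/[C@@H](C)CCC=C(C)C)/C(C)=C/CC[C@@]1(C)[C@H](CCCO[Si](c2ccccc2)(c2ccccc2)C(C)(C)C)/C(=C(/C)CO[Si](c2ccccc2)(c2ccccc2)C(C)(C)C)CC[C@]1(C)O | intermediate
39 | acetate triol | CC(=O)O[C@H](/C=C/[C@@H](C)CCC=C(C)C)/C(C)=C/CC[C@@]1(C)[C@H](CCCO)/C(=C(/C)CO)CC[C@]1(C)O | intermediate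
40 | CNP0259235.1 | CC(=O)O[C@H](/C=C/[C@@H](C)CCC=C(C)C)/C(C)=C/CC[C@@]1(C)[C@H](CCCO)/C(=C(/C)C=O)CC[C@]1(C)O | target

**Step count**
Total: 24 steps. Longest linear sequence: 22 steps (1–3, 5–18, 20–24); steps 4 and 19 are one-step side branches.

**Three steps most likely to fail**

Step 15 (proposed new method). Direct conjugate transfer of methyl to the enone, or oligomerisation of the vinyl ketone, may outrun insertion of the alkyne, because ring closure needs the less populated s-trans enone and an endo-type insertion. The fallback forms the same C3–C4 bond by known chemistry; it sets out from acid 15 and comes back at ketone 27. Acid 15 is activated with carbonyldiimidazole and C-acylated with the magnesium salt of ethyl hydrogen methylmalonate (decarboxylative Claisen condensation) to give β-keto ester F1. Triflation under non-chelating conditions (Tf2O, aqueous Me4NOH, hexane) gives (E)-enol triflate F2, with the triflate cis to the C-methyl group. Ozonolysis of the propenyl group (O3; PPh3) gives aldehyde F3, and vinylmagnesium bromide at –78 °C gives allylic alcohol F4. Hydroboration of the vinyl group with 9-BBN and intramolecular B-alkyl Suzuki–Miyaura coupling (Pd(dppf)Cl2, Ph3As, Cs2CO3, DMF/THF/H2O, high dilution) closes the ring with retention of alkene geometry to give hydroxy ester F5. DIBAL-H reduction gives diol F6, selective silylation of the primary allylic alcohol (TBDPSCl, imidazole) gives silyl ether F7, and Dess–Martin oxidation of the ring alcohol returns 27.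

Step 21. Facial selectivity may be poor (competing attack on the face of the axial C2 chain), or the hindered ketone may enolise. The fallback sets out from 36 and comes back at 37. A Corey–Chaykovsky reaction with dimethylsulfoxonium methylide (Me3S(O)I, NaH, DMSO, rt → 50 °C), whose reversible addition places the new C–C bond equatorially, gives spiro-epoxide F8. LiEt3BH (THF, 0 °C) then opens the epoxide at its CH2 terminus to give 37, so the methyl group arises by hydride delivery instead of methyl addition.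

Step 20. Catalyst control at the new carbinol centre may erode through background addition of the uncatalysed zinc reagent or transfer of methyl instead of the alkenyl group. The fallback sets out from 30 (with alkyne 33) and comes back at 37. Zinc-mediated asymmetric alkynylation of the enal (33, Me2Zn, the ProPhenol ligand enantiomer that directs Re-face addition, Ph3PO, toluene, 0 °C) gives propargylic alcohol F9, with the ketone untouched. MeLi/CeCl3 addition to the ring ketone, as in step 21, gives propargylic diol F10. Alkoxide-directed trans-hydroalumination with Red-Al (THF, 0 °C → rt) and protonolysis then give the (E)-allylic alcohol 37.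

**Further compounds**
F1 | step 15 | ethyl (4S,5R,6E)-5-[3-(TBS-oxy)propyl]-4-[3-(TBDPS-oxy)propyl]-2,5-dimethyl-3-oxooct-6-enoate | CC(C)(C)[Si](C)(C)OCCC[C@@](/C=C/C)(C)[C@H](CCCO[Si](c1ccccc1)(c1ccccc1)C(C)(C)C)C(=O)C(C)C(=O)OCC
F2 | step 15 | (E)-enol triflate of F1 (triflate cis to C-methyl) | CC(C)(C)[Si](C)(C)OCCC[C@@](/C=C/C)(C)[C@H](CCCO[Si](c1ccccc1)(c1ccccc1)C(C)(C)C)/C(OS(=O)(=O)C(F)(F)F)=C(/C)C(=O)OCC
F3 | step 15 | aldehyde from ozonolysis of F2 | CC(C)(C)[Si](C)(C)OCCC[C@@](C=O)(C)[C@H](CCCO[Si](c1ccccc1)(c1ccccc1)C(C)(C)C)/C(OS(=O)(=O)C(F)(F)F)=C(/C)C(=O)OCC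
F4 | step 15 | vinyl carbinol from F3 (carbinol epimers) | CC(C)(C)[Si](C)(C)OCCC[C@@](C(O)C=C)(C)[C@H](CCCO[Si](c1ccccc1)(c1ccccc1)C(C)(C)C)/C(OS(=O)(=O)C(F)(F)F)=C(/C)C(=O)OCC
F5 | step 15 | cyclised hydroxy ester, ethyl (2Z)-2-cyclohexylidenepropanoate type | CC(C)(C)[Si](C)(C)OCCC[C@@]1(C)[C@H](CCCO[Si](c2ccccc2)(c2ccccc2)C(C)(C)C)/C(=C(/C)C(=O)OCC)CCC1O
F6 | step 15 | diol from reduction of F5 | CC(C)(C)[Si](C)(C)OCCC[C@@]1(C)[C@H](CCCO[Si](c2ccccc2)(c2ccccc2)C(C)(C)C)/C(=C(/C)CO)CCC1O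
F7 | step 15 | ring alcohol with the allylic oxygen as TBDPS ether | CC(C)(C)[Si](C)(C)OCCC[C@@]1(C)[C@H](CCCO[Si](c2ccccc2)(c2ccccc2)C(C)(C)C)/C(=C(/C)CO[Si](c2ccccc2)(c2ccccc2)C(C)(C)C)CCC1O
F8 | step 21 | spiro-epoxide at C6 of 36 | O[C@H](/C=C/[C@@H](C)CCC=C(C)C)/C(C)=C/CC[C@@]1(C)[C@H](CCCO[Si](c2ccccc2)(c2ccccc2)C(C)(C)C)/C(=C(/C)CO[Si](c2ccccc2)(c2ccccc2)C(C)(C)C)CC[C@@]12CO2
F9 | step 20 | (S)-propargylic alcohol from 30 and 33 | O[C@H](C#C[C@@H](C)CCC=C(C)C)/C(C)=C/CC[C@@]1(C)[C@H](CCCO[Si](c2ccccc2)(c2ccccc2)C(C)(C)C)/C(=C(/C)CO[Si](c2ccccc2)(c2ccccc2)C(C)(C)C)CCC1=O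
F10 | step 20 | propargylic diol after methyl addition to F9 | O[C@H](C#C[C@@H](C)CCC=C(C)C)/C(C)=C/CC[C@@]1(C)[C@H](CCCO[Si](c2ccccc2)(c2ccccc2)C(C)(C)C)/C(=C(/C)CO[Si](c2ccccc2)(c2ccccc2)C(C)(C)C)CC[C@]1(C)O
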